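(Readings and results are calculated from invented constants; the scatter is artificial.)

The pace holds still between cedar and oak: 0.00854 /min/equiv from cedar's first reading and 0.00857 /min/equiv from oak's. The pace is the count of turnovers, the natural logarithm of charge over electrophile left, per equivalent of nucleophile per minute.

| flask | electrophile | nucleophile | gas | remark | time |
|---|---|---|---|---|---|
| cedar | 0.064 M | 5.4 equiv | 13 mM (held) | run made earlier |  |
| oak | 0.064 M | 8.5 equiv | 13 mM (held) | run made earlier |  |
| flask | 0.064 M |  | 13 mM (held) |  | 2.0 h |

| run | time / min | product / % | electrophile / % |
|---|---|---|---|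
| cedar | 12.0 | 41.2 | 57.5 |
| cedar | 30.0 | 64.5 | 27.1 |
| cedar | 60.0 | 82.4 | 9.9 |
| cedar | 90.0 | 88.0 | 2.9 |
| oak | 25.0 | 77.3 | 16.2 |
| oak | 50.0 | 89.0 | 4.1 |
| oak | 80.0 | 93.0 | 0.7 |
| oak | 90.0 | 91.6 | 1.3 |

(each reading ± 1 percentage point)

- what is said of acid set free includes idle adduct
- at the start none of free base is dissolved
- the amount of nucleophile is what is sought; it is there from the start
- reactions considered so far: electrophile + nucleophile -> acid set free + product; nucleophile + acid set free <-> protonated nucleophile; acid set free + free base <-> salt of the base; acid set free + free base <-> idle adduct; electrophile <-> dormant form; gas <-> free base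

1. the equivalents of nucleophile at which the part of the electrophile that has reacted at 2.0 h is just 95%

Reading "reacted" as 5.00% of the charge left as electrophile, the new flask must make 3.00 turnovers in 2.0 h.

The first reckoning here uses the pace. A constant pace would ask for 2.92 equiv, but the reaction consumes nucleophile, so the pace acts on the charge minus a mean loss. Oak at 50.0 min stands at 3.19 turnovers, close to the depth wanted, and shows a mean loss of 1.02 equiv. Adding that loss gives 3.94 equiv.

The second reckoning ignores the first readings. Late turnovers per minute are 0.0393 /min for cedar and 0.0639 /min for oak, and a straight line through them gives 3.58 equiv.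

The two part, and the line is the suspect. Its slope, 0.00792 /min/equiv, is lower than the pace, and it rests on readings of 2.9% and 4.1% that carry a scatter of 1 percentage point. The reckoning kept here is 3.94 equiv.

The forecast is 3.9 equiv, within 3.3 equiv to 4.8 equiv, and among its grounds is that “Acid not taken by the limited base would also tie up nucleophile”.

    electrophile + nucleophile → acid set free + product (k = 0.00223 /M/s)
    nucleophile + acid set free ⇌ protonated nucleophile, settled at all times (K = 62300 /M)
    acid set free + free base ⇌ salt of the base, settled at all times (K = 166 /M)
    acid set free + free base ⇌ idle adduct, settled at all times (K = 23.5 /M)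
    electrophile ⇌ dormant form (K = 2.10, k = 7.14 × 10⁻⁵ /s)
    gas ⇌ free base, rate k6*(csat - [free base]) (kL = 0.0198 /s)

The flask needs 3.87 equiv. At that charge 57.0% of the nucleophile is still free at 2.00 h. Over the first 1.00 h the free share runs from the whole charge down to 63.1%, and the pace on the mean of those two ends gives 1.62 turnovers. With 82.1% of the electrophile used at 1.00 h, the flask's own count is 1.72.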